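Ring C of the flavonol is disconnected at O1–C2 and C3–C4. This uses the fact that O1 and C4 both hang on ring A as an ortho-hydroxy aldehyde, while C2 (carrying ring B) and C3 form a two-carbon unit that a β-nitrostyrene can deliver, its nitro group serving as the masked C3 oxygen. One base-mediated annulation joins a fully substituted salicylaldehyde, which already holds both prenyl groups at the future C6 and C8 and MOM ethers at the future O5 and O7, to a MOM-protected 4-hydroxy-β-nitrostyrene and closes the pyran ring as a 2-aryl-3-nitro-2H-chromene. Alkaline peroxide then converts the nitroalkene into the 3-hydroxy-4-one, and acid frees the phenols.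

Key step: step 8

Remark: prenyl = 3-methylbut-2-en-1-yl and MOM = methoxymethyl; the target is achiral and every chiral intermediate is racemic, so no absolute configuration has to be controlled.

Step 1
Reactants: 1 phloroglucinol
Product: 2 1,3,5-tris(methoxymethoxy)benzene
Conditions: NaH (3.3 equiv), MOMCl (3.3 equiv), DMF, 0 °C to rt
Reagents that add atoms: chloromethyl methyl ether (MOMCl), COCCl
Why: Williamson O-alkylation of the sodium phenoxides by the reactive α-chloro ether should cap all three hydroxyls as acetals, which later direct the ortho-lithiations.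

Step 2
Reactants: 2 1,3,5-tris(methoxymethoxy)benzene; 3 prenyl bromide
Product: 5 1,3,5-tris(methoxymethoxy)-2-(3-methylbut-2-en-1-yl)benzene, via aryllithium 4 (not isolated)
Conditions: n-BuLi (1.1 equiv), THF, 0 °C; then 3 (1.2 equiv), −78 °C to rt
Reagents that add atoms: none
Why: Directed ortho-metalation removes a ring proton flanked by two coordinating MOM ethers, and the aryllithium should be alkylated at the unhindered primary carbon of the allylic bromide (SN2).

Step 3
Reactants: 5 1,3,5-tris(methoxymethoxy)-2-(3-methylbut-2-en-1-yl)benzene; 3 prenyl bromide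
Product: 7 1,3,5-tris(methoxymethoxy)-2,4-bis(3-methylbut-2-en-1-yl)benzene, via aryllithium 6 (not isolated)
Conditions: n-BuLi (1.1 equiv), THF, 0 °C; then 3 (1.2 equiv), −78 °C to rt
Reagents that add atoms: none
Why: A second directed ortho-metalation at one of the two equivalent ring positions, each again flanked by two MOM ethers so that chelation-assisted ring deprotonation should outrun removal of the benzylic–allylic CH2 hydrogens, is followed by the same SN2 alkylation.

Step 4
Reactants: 7 1,3,5-tris(methoxymethoxy)-2,4-bis(3-methylbut-2-en-1-yl)benzene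
Product: 10 2,4,6-tris(methoxymethoxy)-3,5-bis(3-methylbut-2-en-1-yl)benzaldehyde, via aryllithium 8 (not isolated), via lithium hemiaminolate 9 (not isolated)
Conditions: n-BuLi (1.1 equiv), THF, 0 °C; DMF (3 equiv), 0 °C to rt; then H2O
Reagents that add atoms: N,N-dimethylformamide (DMF), CN(C)C=O
Why: Directed ortho-metalation at the last ring C–H and Bouveault-type formylation, in which the aryllithium adds to DMF to give a tetrahedral lithium hemiaminolate that releases the aldehyde only on aqueous quench, so over-addition is excluded.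

Step 5
Reactants: 10 2,4,6-tris(methoxymethoxy)-3,5-bis(3-methylbut-2-en-1-yl)benzaldehyde
Product: 11 2-hydroxy-4,6-bis(methoxymethoxy)-3,5-bis(3-methylbut-2-en-1-yl)benzaldehyde
Conditions: MgBr2·OEt2 (1.2 equiv), Et2O/toluene, 0 °C to rt; then H2O
Reagents that add atoms: none
Why: Chelation-controlled Lewis-acid acetal cleavage, in which magnesium bridges the formyl oxygen and one ortho MOM ether while bromide removes the methoxymethyl group; once one phenoxide and the formyl oxygen are tied up on magnesium the second ortho acetal is deactivated, the para MOM ether cannot chelate, and the prenyl alkenes meet no protic acid.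

Step 6
Reactants: 12 4-hydroxybenzaldehyde
Product: 13 4-(methoxymethoxy)benzaldehyde
Conditions: NaH (1.1 equiv), MOMCl (1.1 equiv), DMF, 0 °C to rt
Reagents that add atoms: chloromethyl methyl ether (MOMCl), COCCl
Why: Williamson O-alkylation of the phenoxide, the non-enolisable aldehyde being inert to NaH, masks the phenol that would otherwise quench the nitroalkene as an acceptor in step 8.

Step 7
Reactants: 13 4-(methoxymethoxy)benzaldehyde; 14 nitromethane
Product: 16 (E)-1-(methoxymethoxy)-4-(2-nitroethenyl)benzene, via nitroaldol 15 (not isolated)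
Conditions: NH4OAc (0.5 equiv), 14 as solvent, 90 °C
Reagents that add atoms: none
Why: Henry (nitroaldol) condensation, in which addition of nitromethane to the aldehyde and E1cB dehydration of the β-nitro alcohol should give the conjugated, thermodynamically favoured E-nitroalkene in a medium too weakly acidic to cleave the MOM ether.

Step 8
Reactants: 11 2-hydroxy-4,6-bis(methoxymethoxy)-3,5-bis(3-methylbut-2-en-1-yl)benzaldehyde; 16 (E)-1-(methoxymethoxy)-4-(2-nitroethenyl)benzene
Product: 19 5,7-bis(methoxymethoxy)-2-[4-(methoxymethoxy)phenyl]-3-nitro-6,8-bis(3-methylbut-2-en-1-yl)-2H-chromene (racemic), via Michael adduct 17 (not isolated), via nitrochromanol 18 (not isolated)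
Conditions: DABCO (1.0 equiv), 16 (1.5 equiv), MeCN, 4 Å MS, 50 °C
Reagents that add atoms: none
Why: DABCO generates the single phenoxide of 11, which adds to the aryl-bearing carbon of nitroalkene 16 (O1–C2, oxa-Michael) to give 17; its nitronate carbon then attacks the neighbouring formyl group (C3–C4, intramolecular Henry) to give 18, and E1cB loss of water delivers the conjugated nitrochromene 19. The closest known reaction type is the amine-promoted tandem oxa-Michael–Henry condensation of salicylaldehydes with β-nitrostyrenes. Ring C closes in a 6-exo-trig mode, the attacked carbonyl carbon lying inside the new ring and its oxygen outside. The one new stereocentre, C2, forms without control as a racemate, which does not matter because C2 becomes trigonal in step 9. The step needs only chemo- and regioselectivity: 11 has one free hydroxyl, the polarity of the nitroalkene sends oxygen to the benzylic carbon and the nitronate carbon to the aldehyde, the reversible Michael addition is drawn forward by the irreversible dehydration, and an amine base leaves MOM ethers and prenyl alkenes untouched.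

Step 9
Reactants: 19 5,7-bis(methoxymethoxy)-2-[4-(methoxymethoxy)phenyl]-3-nitro-6,8-bis(3-methylbut-2-en-1-yl)-2H-chromene
Product: 22 3-hydroxy-5,7-bis(methoxymethoxy)-2-[4-(methoxymethoxy)phenyl]-6,8-bis(3-methylbut-2-en-1-yl)-4H-chromen-4-one, via nitro epoxide 20 (not isolated), via dihydroflavonol 21 (not isolated)
Conditions: H2O2 (30% aq., 3 equiv), NaOH (2 M aq., 3 equiv), MeOH/THF, 0 °C to rt; then AcOH to pH 6
Reagents that add atoms: hydrogen peroxide, OO; sodium hydroxide, [Na+].[OH-]
Why: Weitz–Scheffer nucleophilic epoxidation of the electron-poor nitroalkene gives 20, opening of the oxirane by hydroxide at benzylic C4 with loss of nitrite followed by an enediol shift gives 21, and alkaline peroxide should dehydrogenate 21 to the flavonol as in the last stage of an Algar–Flynn–Oyamada reaction, the electron-rich prenyl alkenes being inert to nucleophilic peroxide and the C2 stereocentre being erased.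

Step 10
Reactants: 22 3-hydroxy-5,7-bis(methoxymethoxy)-2-[4-(methoxymethoxy)phenyl]-6,8-bis(3-methylbut-2-en-1-yl)-4H-chromen-4-one
Product: 23 6,8-diprenylkaempferol
Conditions: HCl (3 M aq.)/MeOH/THF, 45 °C
Reagents that add atoms: none
Why: Acid-catalysed acetal methanolysis should remove the three aryl MOM ethers as dimethoxymethane, dilute acid at moderate temperature and close monitoring keeping the prenyl groups from cyclising onto the neighbouring phenols.

Compound list
1 | phloroglucinol | Oc1cc(O)cc(O)c1 | starting material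
2 | 1,3,5-tris(methoxymethoxy)benzene | COCOc1cc(OCOC)cc(OCOC)c1 | intermediate
3 | prenyl bromide (1-bromo-3-methylbut-2-ene) | CC(C)=CCBr | starting material
4 | [2,4,6-tris(methoxymethoxy)phenyl]lithium | [Li]c1c(OCOC)cc(OCOC)cc1OCOC | intermediate (not isolated)
5 | 1,3,5-tris(methoxymethoxy)-2-(3-methylbut-2-en-1-yl)benzene | COCOc1cc(OCOC)c(CC=C(C)C)c(OCOC)c1 | intermediate
6 | [2,4,6-tris(methoxymethoxy)-3-(3-methylbut-2-en-1-yl)phenyl]lithium | [Li]c1c(OCOC)cc(OCOC)c(CC=C(C)C)c1OCOC | intermediate (not isolated)
7 | 1,3,5-tris(methoxymethoxy)-2,4-bis(3-methylbut-2-en-1-yl)benzene | COCOc1cc(OCOC)c(CC=C(C)C)c(OCOC)c1CC=C(C)C | intermediate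
8 | [2,4,6-tris(methoxymethoxy)-3,5-bis(3-methylbut-2-en-1-yl)phenyl]lithium | [Li]c1c(OCOC)c(CC=C(C)C)c(OCOC)c(CC=C(C)C)c1OCOC | intermediate (not isolated)
9 | lithium (dimethylamino)[2,4,6-tris(methoxymethoxy)-3,5-bis(3-methylbut-2-en-1-yl)phenyl]methanolate (racemic) | [Li]OC(N(C)C)c1c(OCOC)c(CC=C(C)C)c(OCOC)c(CC=C(C)C)c1OCOC | intermediate (not isolated)
10 | 2,4,6-tris(methoxymethoxy)-3,5-bis(3-methylbut-2-en-1-yl)benzaldehyde | O=Cc1c(OCOC)c(CC=C(C)C)c(OCOC)c(CC=C(C)C)c1OCOC | intermediate
11 | 2-hydroxy-4,6-bis(methoxymethoxy)-3,5-bis(3-methylbut-2-en-1-yl)benzaldehyde | O=Cc1c(O)c(CC=C(C)C)c(OCOC)c(CC=C(C)C)c1OCOC | intermediate (key-step precursor)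
12 | 4-hydroxybenzaldehyde | O=Cc1ccc(O)cc1 | starting material
13 | 4-(methoxymethoxy)benzaldehyde | COCOc1ccc(C=O)cc1 | intermediate
14 | nitromethane | C[N+](=O)[O-] | starting material
15 | 1-[4-(methoxymethoxy)phenyl]-2-nitroethan-1-ol (racemic) | COCOc1ccc(C(O)C[N+](=O)[O-])cc1 | intermediate (not isolated)
16 | (E)-1-(methoxymethoxy)-4-(2-nitroethenyl)benzene | COCOc1ccc(/C=C/[N+](=O)[O-])cc1 | intermediate (key-step precursor)
17 | 2-{1-[4-(methoxymethoxy)phenyl]-2-nitroethoxy}-4,6-bis(methoxymethoxy)-3,5-bis(3-methylbut-2-en-1-yl)benzaldehyde (racemic; present as its nitronate) | O=Cc1c(OC(C[N+](=O)[O-])c2ccc(OCOC)cc2)c(CC=C(C)C)c(OCOC)c(CC=C(C)C)c1OCOC | intermediate (not isolated)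
18 | 5,7-bis(methoxymethoxy)-2-[4-(methoxymethoxy)phenyl]-3-nitro-6,8-bis(3-methylbut-2-en-1-yl)chroman-4-ol (racemic mixture of diastereomers, configuration not defined) | COCOc1ccc(C2Oc3c(CC=C(C)C)c(OCOC)c(CC=C(C)C)c(OCOC)c3C(O)C2[N+](=O)[O-])cc1 | intermediate (not isolated)
19 | 5,7-bis(methoxymethoxy)-2-[4-(methoxymethoxy)phenyl]-3-nitro-6,8-bis(3-methylbut-2-en-1-yl)-2H-chromene (racemic at C2) | COCOc1ccc(C2Oc3c(CC=C(C)C)c(OCOC)c(CC=C(C)C)c(OCOC)c3C=C2[N+](=O)[O-])cc1 | intermediate (key-step product)
20 | 3,4-epoxy-5,7-bis(methoxymethoxy)-2-[4-(methoxymethoxy)phenyl]-3-nitro-6,8-bis(3-methylbut-2-en-1-yl)chroman (racemic; oxirane oxygen expected on the face opposite the C2 aryl group; one enantiomer drawn) | COCOc1ccc(cc1)[C@H]2Oc3c(CC=C(C)C)c(OCOC)c(CC=C(C)C)c(OCOC)c3[C@@H]4O[C@]24[N+](=O)[O-] | intermediate (not isolated)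
21 | trans-3-hydroxy-5,7-bis(methoxymethoxy)-2-[4-(methoxymethoxy)phenyl]-6,8-bis(3-methylbut-2-en-1-yl)chroman-4-one (racemic; one enantiomer drawn) | COCOc1ccc(cc1)[C@@H]2[C@@H](O)C(=O)c3c(OCOC)c(CC=C(C)C)c(OCOC)c(CC=C(C)C)c3O2 | intermediate (not isolated)
22 | 3-hydroxy-5,7-bis(methoxymethoxy)-2-[4-(methoxymethoxy)phenyl]-6,8-bis(3-methylbut-2-en-1-yl)-4H-chromen-4-one | COCOc1ccc(-c2oc3c(CC=C(C)C)c(OCOC)c(CC=C(C)C)c(OCOC)c3c(=O)c2O)cc1 | intermediate
23 | 6,8-diprenylkaempferol, 3,5,7-trihydroxy-2-(4-hydroxyphenyl)-6,8-bis(3-methylbut-2-en-1-yl)-4H-chromen-4-one (achiral) | CC(C)=CCc1c(O)c(CC=C(C)C)c2oc(-c3ccc(O)cc3)c(O)c(=O)c2c1O | target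

Total step count: 10. Longest linear sequence: 8 steps (steps 1 to 5, then 8 to 10, from phloroglucinol); steps 6 and 7 form the two-step side branch to nitroalkene 16.

Steps most likely to fail

Step 8. The oxa-Michael addition of a hindered, hydrogen-bonded phenoxide to an electron-rich nitroalkene may stay on the starting-material side of its equilibrium, and the Henry closure onto an aldehyde flanked by two ortho substituents may be too slow to compete with base-induced decay of the nitroalkene. The fallback builds ring C by chalcone oxidation instead, setting out from 11 and returning at 22, so that steps 8 and 9 are bypassed. Addition of MeMgBr (3 equiv, THF, 0 °C) to 11 should give 1-[2-hydroxy-4,6-bis(methoxymethoxy)-3,5-bis(3-methylbut-2-en-1-yl)phenyl]ethan-1-ol F1. Oxidation of the benzylic carbinol with MnO2 (CH2Cl2, rt) should give 1-[2-hydroxy-4,6-bis(methoxymethoxy)-3,5-bis(3-methylbut-2-en-1-yl)phenyl]ethan-1-one F2. Claisen–Schmidt condensation of F2 with aldehyde 13 (KOH, EtOH, rt) should give (E)-1-[2-hydroxy-4,6-bis(methoxymethoxy)-3,5-bis(3-methylbut-2-en-1-yl)phenyl]-3-[4-(methoxymethoxy)phenyl]prop-2-en-1-one F3. Algar–Flynn–Oyamada oxidation of F3 (NaOH, H2O2, MeOH, 0 °C) then leads to flavonol 22, with competing aurone formation from the ortho-alkoxy chalcone as the known weakness of this detour.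

Step 9. The cascade may stall before dehydrogenation, the chromene may ring-open by retro-oxa-Michael reaction before it is epoxidised, or excess peroxide may degrade the flavonol once formed. The fallback separates oxygen transfer from dehydrogenation, setting out from 19 and returning at 22. Epoxidation and nitrite loss are run cold with limited oxidant (H2O2 1.2 equiv, NaOH, MeOH/THF, −10 °C) and dihydroflavonol 21 is isolated. Its C3 carbinol is then oxidised with Dess–Martin periodinane (NaHCO3, CH2Cl2, rt), which gives 22 after enolisation of the resulting 1,2-dicarbonyl unit. The detour passes only through compounds already listed, so no further compound arises (F0).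

Step 5. Mono-selectivity may be lost, either through cleavage of the second ortho acetal or through incomplete conversion that leaves mixtures difficult to separate. The fallback gives up selectivity in the cleavage and regains it in a re-protection, setting out from 10 and returning at 11. Excess MgBr2·OEt2 (3 equiv, Et2O/toluene, rt) should remove both chelating ortho MOM groups and give 2,6-dihydroxy-4-(methoxymethoxy)-3,5-bis(3-methylbut-2-en-1-yl)benzaldehyde F4. Treatment with MOMCl (1.05 equiv) and K2CO3 in acetone should then alkylate only one of the two equivalent phenols, because the remaining one is locked in the hydrogen bond to the formyl group.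

Further compounds
F1 | step 8 | 1-[2-hydroxy-4,6-bis(methoxymethoxy)-3,5-bis(3-methylbut-2-en-1-yl)phenyl]ethan-1-ol (racemic) | CC(O)c1c(O)c(CC=C(C)C)c(OCOC)c(CC=C(C)C)c1OCOC
F2 | step 8 | 1-[2-hydroxy-4,6-bis(methoxymethoxy)-3,5-bis(3-methylbut-2-en-1-yl)phenyl]ethan-1-one | CC(=O)c1c(O)c(CC=C(C)C)c(OCOC)c(CC=C(C)C)c1OCOC
F3 | step 8 | (E)-1-[2-hydroxy-4,6-bis(methoxymethoxy)-3,5-bis(3-methylbut-2-en-1-yl)phenyl]-3-[4-(methoxymethoxy)phenyl]prop-2-en-1-one | COCOc1ccc(/C=C/C(=O)c2c(O)c(CC=C(C)C)c(OCOC)c(CC=C(C)C)c2OCOC)cc1
F0 | step 9 | none | none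
F4 | step 5 | 2,6-dihydroxy-4-(methoxymethoxy)-3,5-bis(3-methylbut-2-en-1-yl)benzaldehyde | O=Cc1c(O)c(CC=C(C)C)c(OCOC)c(CC=C(C)C)c1O
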